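## Structural features

The target 23 is a 2H-chromene whose benzene ring carries no hydrogen: it bears O1 and C4 of the pyran ring, a free hydroxyl at C5 and methoxy groups at C6, C7 and C8. C2 of the pyran ring is a fully substituted, oxygen-bearing stereocentre (S) that holds a methyl group and a two-carbon chain leading to a cyclohexane. In the cyclohexane the chain sits on a quaternary carbon C1′ (R, with a methyl), the next ring atom C2′ carries the exocyclic methylidene, and C3′ is a methyl-bearing methine (R). The two ring stereocentres thus flank the sp2 carbon with their methyl groups trans, and two methylene groups separate them from C2, too far for mutual induction. Fragile points are the exocyclic 1,1-disubstituted alkene (acid moves it into the ring or starts cation–olefin cyclisation), the tertiary allylic aryl ether bond C2–O1 (ionisation or electrocyclic ring opening would erase C2), and the electron-rich pentaoxygenated phenol (oxidation to a quinone). The real difficulty is stereochemical: C3′ must be set trans to the C1′ methyl although a 2,2,6-trisubstituted cyclohexanone shows almost no preference between its epimers, and C2 must be set without help from the ring. The key step uses the position of C3′ between C2′ and the ring methylene C4′: taking C3′ out leaves a cyclopentanone whose carbonyl carbon is C2′ and whose α-quaternary carbon is C1′.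

## Logic of the disconnections

23 to 22. The C3=C4 bond of the pyran ring is cut. It is the one ring bond that can be formed without touching C2–O1, and cutting it turns the heterocycle into an aryl ether with two terminal alkenes. The forward metathesis must close the six-membered ring faster than it engages the hindered exocyclic methylidene, under neutral conditions.

22 to 21. The exocyclic C=C bond of the styrene is cut back to a formyl group. The formyl group makes the phenol acidic enough for the etherification and is easier to carry than a vinylphenol. The forward olefination must work on a chelated, doubly ortho-substituted aldehyde beside a free phenol.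

21 to 15 and 20. The bond from the aryl oxygen to the tertiary allylic carbon is cut. This is the convergent bond and the place where a catalyst can set C2. The halves are the terpenoid carbonate 15 and the arene 20; 20 has a mirror plane through its formyl group, so its two hydroxyls need no differentiation. The forward step must attack the more substituted allyl terminus on one face and stop after one etherification.

20 to 17 to 16. The two C–O bonds ortho to the formyl group are cut (through 19 and 18), then the two C–Br bonds. The positions ortho to the formyl group of 16 are its only free ring positions, so the double halogenation has no regiochemical choice. The forward sequence needs two C–O couplings at crowded positions with the aldehyde masked from hydroxide.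

15 to 14 to 12. The carbonate C–O bond is cut, then (through 13) the bond from the alkene carbon to its methyl group and the bond from the other alkene carbon to the CH2OH carbon. Syn-carbometalation of a terminal alkyne gives an isomerically pure (E)-trisubstituted alkene, and that geometric purity is what the etherification later turns into configurational purity at C2. The ring alkene must stay out of the carbometalation.

12 to 11 to 10. The terminal alkyne carbon is removed (aldehyde to alkyne homologation) and the aldehyde is traced to the ester. The forward steps need a partial ester reduction and a mild one-carbon homologation.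

10 to 9. The exocyclic C=CH2 bond is cut to the ketone that the key step delivers. The forward olefination must be non-basic, because C3′ is enolisable in 9, and must spare the ester.

9 to 6 and 8. Both ring bonds of the methyl-bearing methine are cut: the bond to the carbonyl carbon and the bond to the ring CH2. This removes one ring atom and one stereocentre, leaving a single quaternary stereocentre in 6; the excised unit is 8, made from 7. The forward insertion must move the CH2 and not the quaternary carbon, take its configuration from the reagent, insert once and avoid epimerisation.

6 to 3 and 4, 3 to 1 and 2. The bond from the quaternary carbon to the chain is cut (through 5), then the C=N bond. Conjugate addition at the more substituted α-position of a ketimine creates the quaternary stereocentre from racemic 1. The forward step must be regioselective for that position and face-selective under the control of 2.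

## Other disconnections considered

Alternative 1: The cut is a [4+2] disconnection of the cyclohexane across C2′–C3′ and C1′–C6′. In the forward step diene A2 adds to the trisubstituted double bond of the chiral alkoxybutenolide A1, endo and on the face away from the acetal alkoxy group, giving the cis-fused lactone A3.
- In its favour: both ring stereocentres arise in one concerted step. The trans relation of the ring methyls follows from the endo rule and the cis fusion, and the absolute sense comes from a cheap acetal auxiliary. No diazoalkane is needed and no enolisable stereocentre has to be protected. On control of C3′ this alternative is the better plan, because the chosen route needs an external chiral catalyst for that centre.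
- Against it here: a β,β-disubstituted dienophile reacts sluggishly with a 1-substituted diene, so forcing conditions or a Lewis acid that endangers the acetal would be needed. After the cycloaddition the ring alkene must be hydrogenated, the lactone acetal opened, the lactone carbonyl carbon turned into the methylidene by a regioselective elimination, and the acetal carbon extended into the chain.
- Comparison: mechanistically it is a pericyclic reaction with predictable topology against a polar addition and 1,2-shift that depends on a catalyst. In step economy the chosen route reaches 11 in five steps from 1 and is estimated to be several steps shorter. As drawn, A3 carries the (1S,2R,5S)-menthyl group, the less common enantiomeric series of the auxiliary, which is consistent with the (1′R,3′R) ring. The two plans are equal in leaving C2 to the same later etherification.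

Alternative 2: The cut takes O1–C2 and C3–C4 together. Forward, aldehyde 20 and enal A4 (one oxidation from 14) react under a chiral secondary amine: iminium formation, oxa-Michael addition of the phenol to the β-carbon, and aldol condensation of the enamine with the aryl aldehyde give the 3-formylchromene A5, which is then decarbonylated.
- In its favour: the pyran ring and C2 form in one step, with no carbonate, no ylide olefination and no metathesis, and with no branched-versus-linear question. In end-game step economy (three operations from 14 against four) and in regiochemistry this alternative is the better plan.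
- Against it here: the β-carbon of A4 is fully substituted, so the iminium ion is hindered and slow to form. The oxa-Michael step is reversible, the catalyst must tell a methyl group from an unbranched chain, and dienamine formation can scramble the alkene geometry. Removing the formyl group needs stoichiometric or hot rhodium chemistry, under which metal hydrides may isomerise the exocyclic alkene.
- Comparison: the fragments are the same (20 in both). The mechanisms differ: face selection at a tetrasubstituted iminium β-carbon against attack on a π-allyl whose geometry is fixed by the (E)-alkene of 15, and the latter has the closer analogy for methyl/alkyl discrimination. The plans are equal in relying wholly on catalyst control at C2.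

Alternative 3: The cut is the C4a–C5 bond and with it the whole benzene ring. Forward, a metalated 2,2-disubstituted dihydropyran adds to squarate A6 and the adduct is O-methylated to cyclobutenone A7. Heating opens the four-membered ring to a dienylketene, 6π-closure and tautomerisation give chroman A8, and a final dehydrogenation gives 23.
- In its favour: the arene substitution pattern arises with complete regiocontrol, and the C5 hydroxyl (the former ketene oxygen) is automatically distinct from the three methoxy groups. That is better than the arene branch of the chosen plan, which needs a double C–O coupling. C2 would be installed as a tertiary alcohol, so the C2–O bond never has to be made at a crowded phenol, which is also an advantage.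
- Against it here: the enantioenriched dihydropyran poses the same methyl-versus-alkyl problem at a tertiary carbinol, without an equally direct catalytic answer. Metalation and squarate addition add steps. The last step oxidises an electron-rich 5-hydroxychroman next to a sensitive alkene, where quinone formation competes with benzylic dehydrogenation.
- Comparison: it is linear where the chosen plan is convergent, and is estimated to be several steps longer after 14. The key step is a neutral pericyclic cascade; in mildness it is the equal of the palladium and ruthenium steps of the chosen plan.

Key step: step 3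

Remark 1: the configurations of 6, 9 and 23 were checked against the (R), (1R,3R) and (2S,1′R,3′R) assignments and needed no correction; the methyl ester is kept as spectator group because it is inert to diazoalkanes and to the methylenation reagent.

Remark 2 (assumption): the sense of induction of the chiral ligand in step 3 is to be assigned provisionally from the usual models of this catalyst family, while that of the ligand in step 11 is not asserted; both antipodes of each ligand are available, and the one that furnishes (3R) in 9 and (S) at the ether carbon of 21 is the one to be used.

## Route

Step 1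
Reactants: 1 2-methylcyclopentanone (racemic); 2 (S)-1-phenylethylamine
Product: 3 (1S)-N-(2-methylcyclopentylidene)-1-phenylethan-1-amine (mixture of C=N isomers and ring epimers)
Conditions: TsOH (cat.), toluene, reflux, Dean–Stark
Reagents that add atoms: none
Why: Acid-catalysed imine condensation driven by azeotropic removal of water; the labile ring α-centre is irrelevant because the imine reacts through its more substituted secondary enamine tautomer.

Step 2
Reactants: 3 (1S)-N-(2-methylcyclopentylidene)-1-phenylethan-1-amine; 4 methyl acrylate
Product: 6 methyl 3-[(1R)-1-methyl-2-oxocyclopentyl]propanoate, via Michael adduct imine 5 (not isolated)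
Conditions: 4 (1.5 equiv), THF, 40 °C; then 20% aq AcOH, rt
Reagents that add atoms: water, O
Why: Chiral-imine Michael addition (aza-ene-type) of the more substituted secondary enamine tautomer: the acrylate is taken up on the enamine face opposite the phenyl group with concerted N–H transfer, which should set the quaternary centre as (R) with the (S)-amine; aqueous acetic acid then hydrolyses imine 5 and returns the amine.

Step 3
Reactants: 6 methyl 3-[(1R)-1-methyl-2-oxocyclopentyl]propanoate; 7 N-ethyl-N-nitrosourea
Product: 9 methyl 3-[(1R,3R)-1,3-dimethyl-2-oxocyclohexyl]propanoate, via diazoethane 8 (not isolated)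
Conditions: 7, 40% aq KOH, PhMe, −5 °C, cold organic layer dried over KOH; added slowly to 6, Sc(OTf)3 (10 mol%), indanyl-pybox ligand (12 mol%, the enantiomer that furnishes (3R) in 9), PhMe, −78 → −40 °C
Reagents that add atoms: none
Why: The scandium(III)–ligand complex binds the ketone oxygen of 6, and the nucleophilic carbon of 8 adds to the activated carbonyl carbon to give a β-metalloxy alkanediazonium betaine. Loss of dinitrogen is concerted with a 1,2-shift of the ring CH2 that stands anti-periplanar to the C–N2 bond, so both bonds of the new CH(CH3) carbon (to the carbonyl carbon and to the former α-CH2) form in one operation; the closest known reaction type is the Lewis-acid-catalysed Tiffeneau–Demjanov-type homologation of cycloalkanones with non-stabilised diazoalkanes, including scandium(III)/chiral-ligand variants. The six-membered ring arises by ring enlargement through this 1,2-alkyl shift (insertion of one carbon into the C(=O)–CH2 bond) and not by a cyclisation. The new stereocentre C3 is decided in the C–C bond-forming addition, by which carbonyl face is attacked and which face of the diazo carbon is presented, and the shift then replaces N2 with inversion so that this choice is carried into the product; the controlling element is the chiral ligand sphere on scandium, because the α-quaternary carbon (methyl against CH2CH2CO2Me) gives almost no facial bias. The step needs migration of CH2 rather than of the quaternary carbon, and the substrate secures this: the quaternary carbon can only migrate from a rotamer in which the methyl of the diazo carbon is gauche to that fully substituted carbon, whereas the CH2 can migrate from a rotamer in which the methyl is anti to it. It also needs a single insertion, which the structure favours because 9 is an α,α,α′-trisubstituted cyclohexanone, more hindered than 6, and the ester is inert to diazoalkanes. Low temperature, a non-basic medium and a neutral work-up are needed to keep the new enolisable methine from epimerising before step 4; any minor enantiomer of 6 should emerge as a diastereomer of 9 and be removable by chromatography.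

Step 4
Reactants: 9 methyl 3-[(1R,3R)-1,3-dimethyl-2-oxocyclohexyl]propanoate
Product: 10 methyl 3-[(1R,3R)-1,3-dimethyl-2-methylidenecyclohexyl]propanoate
Conditions: Zn, CH2Br2, TiCl4 (pre-formed Lombardo reagent), THF–CH2Cl2, 0 °C → rt
Reagents that add atoms: dibromomethane, BrCBr
Why: Takai–Lombardo methylenation: the titanium-activated gem-dimetallic CH2 reagent is nucleophilic but not basic, so the α-methine is not enolised and the ester is left alone; after this step C3 is allylic and no longer epimerisable.

Step 5
Reactants: 10 methyl 3-[(1R,3R)-1,3-dimethyl-2-methylidenecyclohexyl]propanoate
Product: 11 3-[(1R,3R)-1,3-dimethyl-2-methylidenecyclohexyl]propanal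
Conditions: DIBAL-H (1.1 equiv), CH2Cl2, −78 °C; MeOH, aq Rochelle salt
Reagents that add atoms: none
Why: Partial reduction of a methyl ester by DIBAL-H at low temperature through a tetrahedral aluminium hemiacetal that collapses only on work-up; the isolated alkene is inert.

Step 6
Reactants: 11 3-[(1R,3R)-1,3-dimethyl-2-methylidenecyclohexyl]propanal
Product: 12 (1R,3R)-1-(but-3-yn-1-yl)-1,3-dimethyl-2-methylidenecyclohexane
Conditions: dimethyl (1-diazo-2-oxopropyl)phosphonate, K2CO3, MeOH, 0 °C → rt
Reagents that add atoms: dimethyl (1-diazo-2-oxopropyl)phosphonate, CC(=O)C(=[N+]=[N-])P(=O)(OC)OC
Why: Ohira–Bestmann (Seyferth–Gilbert) homologation: the diazomethylphosphonate anion formed by methanolysis adds to the aldehyde, phosphate is eliminated and the alkylidene carbene rearranges to the terminal alkyne; the carbonate base is harmless because the aldehyde has no α-stereocentre.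

Step 7
Reactants: 12 (1R,3R)-1-(but-3-yn-1-yl)-1,3-dimethyl-2-methylidenecyclohexane
Product: 14 (2E)-5-[(1R,3R)-1,3-dimethyl-2-methylidenecyclohexyl]-3-methylpent-2-en-1-ol, via alkenyldimethylalane 13 (not isolated)
Conditions: Me3Al (2.5 equiv), Cp2ZrCl2 (0.25 equiv), CH2Cl2, 0 °C → rt; then n-BuLi, THF, −78 °C; (CH2O)n, → rt
Reagents that add atoms: trimethylaluminium, C[Al](C)C; paraformaldehyde (as formaldehyde), C=O
Why: Zirconium-catalysed methylalumination (Negishi carboalumination) adds methyl and aluminium syn with aluminium on the terminal carbon, and the alkenyl ate complex is hydroxymethylated with retention, which gives the (E)-trisubstituted allylic alcohol; the hindered 1,1-disubstituted ring alkene should not carbometalate.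

Step 8
Reactants: 14 (2E)-5-[(1R,3R)-1,3-dimethyl-2-methylidenecyclohexyl]-3-methylpent-2-en-1-ol
Product: 15 (2E)-5-[(1R,3R)-1,3-dimethyl-2-methylidenecyclohexyl]-3-methylpent-2-en-1-yl methyl carbonate
Conditions: ClCO2Me, pyridine, CH2Cl2, 0 °C
Reagents that add atoms: methyl chloroformate, COC(=O)Cl
Why: Plain O-acylation of a primary allylic alcohol under buffered conditions, which avoids any acid that could ionise the allylic system.

Step 9
Reactants: 16 3,4,5-trimethoxybenzaldehyde
Product: 17 2,6-dibromo-3,4,5-trimethoxybenzaldehyde
Conditions: NBS (2.3 equiv), TFA (cat.), MeCN, 60 °C
Reagents that add atoms: N-bromosuccinimide, O=C1CCC(=O)N1Br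
Why: Electrophilic aromatic bromination at the only two free ring positions, each ortho and para to methoxy groups; the first bromine deactivates the ring only mildly, so the second substitution should follow on warming.

Step 10
Reactants: 17 2,6-dibromo-3,4,5-trimethoxybenzaldehyde
Product: 20 2,6-dihydroxy-3,4,5-trimethoxybenzaldehyde, via dibromo dimethyl acetal 18 (not isolated), via dihydroxy dimethyl acetal 19 (not isolated)
Conditions: HC(OMe)3, TsOH (cat.), MeOH, 60 °C; K2CO3, concentrate; Pd2(dba)3 (2 mol%), tBuXPhos (8 mol%), KOH (6 equiv), dioxane–H2O, 100 °C, Ar; 1 M HCl, THF, rt
Reagents that add atoms: potassium hydroxide, [K+].[OH-]; water, O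
Why: The acetal shields the aldehyde from hydroxide (Cannizzaro reaction and base-induced deformylation of 2,6-dihalobenzaldehydes); palladium-catalysed C–O coupling with hydroxide, for which the bulky biaryl phosphine promotes reductive elimination at di-ortho-substituted positions, installs both hydroxyls, and acidic work-up releases the aldehyde.

Step 11
Reactants: 15 (2E)-5-[(1R,3R)-1,3-dimethyl-2-methylidenecyclohexyl]-3-methylpent-2-en-1-yl methyl carbonate; 20 2,6-dihydroxy-3,4,5-trimethoxybenzaldehyde
Product: 21 2-({(3S)-5-[(1R,3R)-1,3-dimethyl-2-methylidenecyclohexyl]-3-methylpent-1-en-3-yl}oxy)-6-hydroxy-3,4,5-trimethoxybenzaldehyde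
Conditions: 20 (1.3 equiv), Pd2(dba)3·CHCl3 (2 mol%), DACH-phenyl Trost ligand (6 mol%, the enantiomer that furnishes (S) at the ether carbon), CH2Cl2, 0 °C → rt
Reagents that add atoms: none
Why: Palladium-catalysed asymmetric allylic alkylation (Tsuji–Trost) with a phenol nucleophile: ionisation of the (E)-carbonate gives a geometrically defined π-allyl, and the phenoxide (formed by the liberated methoxide) attacks the more substituted terminus inside the chiral pocket, which sets the ether carbon as (S) under ligand control. Aldehyde 20 is mirror-symmetric, so either hydroxyl gives the same monoether, and the remaining hydroxyl stays chelated to the formyl group and is less nucleophilic; C-allylation is impossible because the ring has no free position.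

Step 12
Reactants: 21 2-({(3S)-5-[(1R,3R)-1,3-dimethyl-2-methylidenecyclohexyl]-3-methylpent-1-en-3-yl}oxy)-6-hydroxy-3,4,5-trimethoxybenzaldehyde
Product: 22 3-({(3S)-5-[(1R,3R)-1,3-dimethyl-2-methylidenecyclohexyl]-3-methylpent-1-en-3-yl}oxy)-2-ethenyl-4,5,6-trimethoxyphenol
Conditions: Ph3PCH3Br (3.0 equiv), KOtBu (2.9 equiv), THF, 0 °C → rt
Reagents that add atoms: methyltriphenylphosphonium bromide, C[P+](c1ccccc1)(c1ccccc1)c1ccccc1.[Br-]
Why: Wittig methylenation; one equivalent of ylide is spent on the phenol, the aldehyde has no enolisable position, and the tertiary allylic aryl ether is stable to base.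

Step 13
Reactants: 22 3-({(3S)-5-[(1R,3R)-1,3-dimethyl-2-methylidenecyclohexyl]-3-methylpent-1-en-3-yl}oxy)-2-ethenyl-4,5,6-trimethoxyphenol
Product: 23 (2S)-2-{2-[(1R,3R)-1,3-dimethyl-2-methylidenecyclohexyl]ethyl}-6,7,8-trimethoxy-2-methyl-2H-chromen-5-ol
Conditions: Grubbs second-generation catalyst (5 mol%), CH2Cl2 (0.01 M), 40 °C, dark
Reagents that add atoms: none
Why: Ring-closing metathesis of the styrene and the vinyl group closes the six-membered 2H-chromene with loss of ethene; the exocyclic methylidene, flanked by a quaternary and a tertiary carbon, should not engage, and the C2–O bond is not touched, so the configuration set in step 11 is kept.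

## Compound list

1 | 2-methylcyclopentanone (racemic) | CC1CCCC1=O | starting material
2 | (S)-1-phenylethylamine | C[C@H](N)c1ccccc1 | starting material
3 | (1S)-N-(2-methylcyclopentylidene)-1-phenylethan-1-amine | C[C@H](N=C1CCCC1C)c1ccccc1 | intermediate
4 | methyl acrylate | C=CC(=O)OC | starting material
5 | methyl 3-[(1R)-1-methyl-2-{[(1S)-1-phenylethyl]imino}cyclopentyl]propanoate | C[C@H](N=C1CCC[C@]1(C)CCC(=O)OC)c1ccccc1 | intermediate (not isolated)
6 | methyl 3-[(1R)-1-methyl-2-oxocyclopentyl]propanoate | O=C1CCC[C@]1(C)CCC(=O)OC | intermediate
7 | N-ethyl-N-nitrosourea | CCN(N=O)C(N)=O | starting material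
8 | diazoethane | CC=[N+]=[N-] | intermediate (not isolated)
9 | methyl 3-[(1R,3R)-1,3-dimethyl-2-oxocyclohexyl]propanoate | O=C1[C@H](C)CCC[C@]1(C)CCC(=O)OC | intermediate
10 | methyl 3-[(1R,3R)-1,3-dimethyl-2-methylidenecyclohexyl]propanoate | C=C1[C@H](C)CCC[C@]1(C)CCC(=O)OC | intermediate
11 | 3-[(1R,3R)-1,3-dimethyl-2-methylidenecyclohexyl]propanal | C=C1[C@H](C)CCC[C@]1(C)CCC=O | intermediate
12 | (1R,3R)-1-(but-3-yn-1-yl)-1,3-dimethyl-2-methylidenecyclohexane | C=C1[C@H](C)CCC[C@]1(C)CCC#C | intermediate
13 | {(1E)-4-[(1R,3R)-1,3-dimethyl-2-methylidenecyclohexyl]-2-methylbut-1-en-1-yl}dimethylalane | C=C1[C@H](C)CCC[C@]1(C)CC/C(C)=C/[Al](C)C | intermediate (not isolated)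
14 | (2E)-5-[(1R,3R)-1,3-dimethyl-2-methylidenecyclohexyl]-3-methylpent-2-en-1-ol | C=C1[C@H](C)CCC[C@]1(C)CC/C(C)=C/CO | intermediate
15 | (2E)-5-[(1R,3R)-1,3-dimethyl-2-methylidenecyclohexyl]-3-methylpent-2-en-1-yl methyl carbonate | C=C1[C@H](C)CCC[C@]1(C)CC/C(C)=C/COC(=O)OC | intermediate
16 | 3,4,5-trimethoxybenzaldehyde | COc1cc(C=O)cc(OC)c1OC | starting material
17 | 2,6-dibromo-3,4,5-trimethoxybenzaldehyde | COc1c(Br)c(C=O)c(Br)c(OC)c1OC | intermediate
18 | 1,3-dibromo-2-(dimethoxymethyl)-4,5,6-trimethoxybenzene | COc1c(Br)c(C(OC)OC)c(Br)c(OC)c1OC | intermediate (not isolated)
19 | 2-(dimethoxymethyl)-4,5,6-trimethoxybenzene-1,3-diol | COc1c(O)c(C(OC)OC)c(O)c(OC)c1OC | intermediate (not isolated)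
20 | 2,6-dihydroxy-3,4,5-trimethoxybenzaldehyde | COc1c(O)c(C=O)c(O)c(OC)c1OC | intermediate
21 | 2-({(3S)-5-[(1R,3R)-1,3-dimethyl-2-methylidenecyclohexyl]-3-methylpent-1-en-3-yl}oxy)-6-hydroxy-3,4,5-trimethoxybenzaldehyde | C=C1[C@H](C)CCC[C@]1(C)CC[C@@](C)(C=C)Oc1c(OC)c(OC)c(OC)c(O)c1C=O | intermediate
22 | 3-({(3S)-5-[(1R,3R)-1,3-dimethyl-2-methylidenecyclohexyl]-3-methylpent-1-en-3-yl}oxy)-2-ethenyl-4,5,6-trimethoxyphenol | C=C1[C@H](C)CCC[C@]1(C)CC[C@@](C)(C=C)Oc1c(OC)c(OC)c(OC)c(O)c1C=C | intermediate
23 | (2S)-2-{2-[(1R,3R)-1,3-dimethyl-2-methylidenecyclohexyl]ethyl}-6,7,8-trimethoxy-2-methyl-2H-chromen-5-ol | C=C1[C@H](C)CCC[C@]1(C)CC[C@@]1(C)C=Cc2c(O)c(OC)c(OC)c(OC)c2O1 | target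

## Step count and least certain steps

Total step count: 13. Longest linear sequence: 11 steps (steps 1–8, then 11–13); the arene branch is steps 9–10.

Step 3 (key step). The most likely failure is poor facial selectivity in the addition of 8 to the scandium-bound ketone, since the substrate offers no bias and the catalyst has not been used with this combination of a quaternary α-carbon and an enolisable new methine. Competing closure of the betaine to an epoxide, Lewis-acid decomposition of 8 and epimerisation during work-up are secondary risks. Compound 7 is a carcinogen and 8 is an explosive gas, so 8 should be handled only as a cold dilute solution behind a shield.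
- Fallback: replace catalyst control by separation and recycling. From 6 the insertion is run with an achiral Lewis acid (Sc(OTf)3 without ligand, or BF3·OEt2), which should give 9 together with its C3 epimer, methyl 3-[(1R,3S)-1,3-dimethyl-2-oxocyclohexyl]propanoate F1. The two diastereomers are separated by chromatography. F1 is re-equilibrated with NaOMe in MeOH, where only the methine can epimerise, and separated again. The fallback sets out from 6 and comes back at 9.

Step 11. The doubly ortho-substituted, hydrogen-bonded phenoxide is a reluctant nucleophile for the tertiary allyl terminus. Attack may drift to the primary terminus, and because the aryloxide is a good leaving group the product can re-ionise on palladium, which would erode both the branched selectivity and the facial selectivity. The reaction should be stopped at full conversion and kept cold.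
- Fallback: resolution in place of catalyst control. Material of insufficient purity at C2 is carried through steps 12 and 13. The resulting 23 is acylated at the 5-hydroxyl with (1S)-camphanic chloride (Et3N, DMAP, CH2Cl2) to the (2S)-chromenyl (1S,4R)-camphanate F6. The auxiliary sits peri to C4 and near C2, so the C2-epimeric esters should be separable by chromatography or crystallisation. Saponification of pure F6 (LiOH, THF–H2O, 0 °C, then mild acid) returns 23. The fallback sets out from 23 and comes back at 23.

Step 10. The second C–O coupling may stall, because the phenoxide formed in the first coupling deactivates the ring toward oxidative addition; hydrodebromination and air oxidation of the electron-rich diol in hot base are further risks.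
- Fallback: masked oxygen nucleophile in place of hydroxide. Acetal 18 is isolated after the acetalisation and subjected to Ullmann etherification with sodium benzyloxide (BnOH, NaH, CuI cat., toluene–DMF, 110 °C). This gives 1,3-bis(benzyloxy)-2-(dimethoxymethyl)-4,5,6-trimethoxybenzene F5, which is neutral and easy to purify. Hydrogenolysis (H2, Pd/C, EtOAc) then gives 19, and the acidic work-up of step 10 gives 20. The fallback sets out from 18 and comes back at 19.

Step 4. The carbonyl group is shielded by a quaternary and a tertiary α-carbon, so conversion may be incomplete, and long exposure to the titanium Lewis acid raises the risk of epimerisation at C3.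
- Fallback: titanocene methylidene chemistry, with a different route to 14. Ketone 9 is heated with excess Cp2TiMe2 (Petasis reagent, toluene, 70 °C), which methylenates the ketone and also turns the ester into a methyl enol ether, giving (1R,3R)-1-(3-methoxybut-3-en-1-yl)-1,3-dimethyl-2-methylidenecyclohexane F2. Brief treatment with dilute oxalic acid in wet THF hydrolyses only the enol ether to 4-[(1R,3R)-1,3-dimethyl-2-methylidenecyclohexyl]butan-2-one F3. Horner–Wadsworth–Emmons olefination (triethyl phosphonoacetate, NaH, THF) gives ethyl (2E)-5-[(1R,3R)-1,3-dimethyl-2-methylidenecyclohexyl]-3-methylpent-2-enoate F4; the (Z)-isomer, expected as a minor product, must be removed by chromatography. DIBAL-H reduction of F4 gives 14. The fallback sets out from 9 and comes back at 14, bypassing steps 5–7.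

## Further compounds

F1 | step 3 | methyl 3-[(1R,3S)-1,3-dimethyl-2-oxocyclohexyl]propanoate | O=C1[C@@H](C)CCC[C@]1(C)CCC(=O)OC
F2 | step 4 | (1R,3R)-1-(3-methoxybut-3-en-1-yl)-1,3-dimethyl-2-methylidenecyclohexane | C=C1[C@H](C)CCC[C@]1(C)CCC(=C)OC
F3 | step 4 | 4-[(1R,3R)-1,3-dimethyl-2-methylidenecyclohexyl]butan-2-one | C=C1[C@H](C)CCC[C@]1(C)CCC(C)=O
F4 | step 4 | ethyl (2E)-5-[(1R,3R)-1,3-dimethyl-2-methylidenecyclohexyl]-3-methylpent-2-enoate | C=C1[C@H](C)CCC[C@]1(C)CC/C(C)=C/C(=O)OCC
F5 | step 10 | 1,3-bis(benzyloxy)-2-(dimethoxymethyl)-4,5,6-trimethoxybenzene | COc1c(OCc2ccccc2)c(C(OC)OC)c(OCc2ccccc2)c(OC)c1OC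
F6 | step 11 | (2S)-2-{2-[(1R,3R)-1,3-dimethyl-2-methylidenecyclohexyl]ethyl}-6,7,8-trimethoxy-2-methyl-2H-chromen-5-yl (1S,4R)-4,7,7-trimethyl-3-oxo-2-oxabicyclo[2.2.1]heptane-1-carboxylate | C=C1[C@H](C)CCC[C@]1(C)CC[C@@]1(C)C=Cc2c(OC(=O)[C@@]34CC[C@@](C)(C(=O)O3)C4(C)C)c(OC)c(OC)c(OC)c2O1
A1 | alternative 1 | (5S)-4-methyl-5-{[(1S,2R,5S)-5-methyl-2-(propan-2-yl)cyclohexyl]oxy}furan-2(5H)-one | CC1=CC(=O)O[C@@H]1O[C@H]2C[C@@H](C)CC[C@@H]2C(C)C
A2 | alternative 1 | (3E)-penta-1,3-diene | C=C/C=C/C
A3 | alternative 1 | cis-fused (3S)-3-[(1S,2R,5S)-menthyloxy]-3a,7-dimethyl-3a,4,7,7a-tetrahydroisobenzofuran-1(3H)-one, 7-methyl cis to the lactone ring | C[C@@H]1C=CC[C@]2(C)[C@@H](O[C@H]3C[C@@H](C)CC[C@@H]3C(C)C)OC(=O)[C@H]12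
A4 | alternative 2 | (2E)-5-[(1R,3R)-1,3-dimethyl-2-methylidenecyclohexyl]-3-methylpent-2-enal | C=C1[C@H](C)CCC[C@]1(C)CC/C(C)=C/C=O
A5 | alternative 2 | (2S)-2-{2-[(1R,3R)-1,3-dimethyl-2-methylidenecyclohexyl]ethyl}-5-hydroxy-6,7,8-trimethoxy-2-methyl-2H-chromene-3-carbaldehyde | C=C1[C@H](C)CCC[C@]1(C)CC[C@@]1(C)C(C=O)=Cc2c(O)c(OC)c(OC)c(OC)c2O1
A6 | alternative 3 | dimethyl squarate (3,4-dimethoxycyclobut-3-ene-1,2-dione) | COC1=C(OC)C(=O)C1=O
A7 | alternative 3 | 4-[(2R)-2-{2-[(1R,3R)-1,3-dimethyl-2-methylidenecyclohexyl]ethyl}-2-methyl-3,4-dihydro-2H-pyran-6-yl]-2,3,4-trimethoxycyclobut-2-en-1-one (mixture at the cyclobutenone C4) | C=C1[C@H](C)CCC[C@]1(C)CC[C@@]1(C)CCC=C(O1)C1(OC)C(OC)=C(OC)C1=O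
A8 | alternative 3 | (2S)-2-{2-[(1R,3R)-1,3-dimethyl-2-methylidenecyclohexyl]ethyl}-6,7,8-trimethoxy-2-methyl-3,4-dihydro-2H-chromen-5-ol | C=C1[C@H](C)CCC[C@]1(C)CC[C@@]1(C)CCc2c(O)c(OC)c(OC)c(OC)c2O1
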